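**Plan**
- Retrosynthesis cuts, in this order: the 5'-O–pivaloyl ester bond; O1–C8a of the pyranone (the only ring-forming bond); C2–C3 (enolate acylation); C4–C4a (aryllithium plus Weinreb amide); and the B-ring C5'–O bond (bromination, then hydroxylation).
- Forward: rings A and B are bought as benzenoids and joined through the C4–C3–C2 chain as an open 2-methoxy-1,3-diketone. Ring C is closed last by anodic C–O bond formation, and the pivalate is then removed.
- Enabling feature: O6–H of ring A is para to C8a, the carbon that must receive O1. Oxidising this single free phenol makes C8a electrophilic right next to the oxygen of the ring-B carbonyl.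
- Stereochemistry: none to set. The target is achiral; C2 of the diketone is racemic and enolisable and becomes sp2 on ring closure.

Key step: step 9

Assumption: the target SMILES carries no stereodescriptor and the molecule has no stereogenic element, so the compound as drawn is the only species to be made. Compounds 1, 2, 4, 8 and 11 are taken as commercial.

**Step 1**
Reactants: 1 5-bromo-2-methoxyphenol; 2 benzyl bromide
Product: 3 2-(benzyloxy)-4-bromo-1-methoxybenzene
Conditions: BnBr (1.1 equiv), K2CO3, DMF, rt
Reagents that add atoms: benzyl bromide (2), BrCc1ccccc1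
Why: Williamson ether synthesis on the phenoxide masks the future 6-OH as a benzyl ether that should survive organolithium and enolate chemistry and can later be removed by hydrogenolysis without touching an aryl pivalate.

**Step 2**
Reactants: 3 2-(benzyloxy)-4-bromo-1-methoxybenzene; 4 N,2-dimethoxy-N-methylacetamide
Product: 7 1-[3-(benzyloxy)-4-methoxyphenyl]-2-methoxyethan-1-one, via aryllithium 5 (not isolated), via tetrahedral lithium adduct 6 (not isolated)
Conditions: n-BuLi (1.05 equiv), THF, −78 °C; then 4, −78 → 0 °C; aq. NH4Cl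
Reagents that add atoms: N,2-dimethoxy-N-methylacetamide (4), COCC(=O)N(C)OC
Why: Bromine–lithium exchange should outrun any deprotonation at −78 °C, and the aryllithium adds only once to the Weinreb amide (Weinreb ketone synthesis) because the chelated adduct 6 collapses to the α-methoxy ketone only on work-up.

**Step 3**
Reactants: 8 2,4-dimethoxybenzoic acid
Product: 9 5-bromo-2,4-dimethoxybenzoic acid
Conditions: Br2 (1.05 equiv), AcOH, rt
Reagents that add atoms: bromine, BrBr
Why: Electrophilic aromatic bromination should go to C5, which is para to the 2-methoxy and ortho to the 4-methoxy group, whereas C3 is flanked by two substituents and C6 is meta to both donors.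

**Step 4**
Reactants: 9 5-bromo-2,4-dimethoxybenzoic acid
Product: 10 5-hydroxy-2,4-dimethoxybenzoic acid
Conditions: Pd2(dba)3 (cat.), t-BuXPhos (cat.), KOH (4 equiv), 1,4-dioxane/H2O, 100 °C, degassed; then 1 M HCl
Reagents that add atoms: potassium hydroxide, [K+].[OH-]
Why: Palladium-catalysed C–O coupling of an aryl bromide with hydroxide (Buchwald-type hydroxylation with a bulky biaryl phosphine) tolerates the carboxylate and the electron-rich ring and should release the phenol on acidification.

**Step 5**
Reactants: 10 5-hydroxy-2,4-dimethoxybenzoic acid; 11 pivaloyl chloride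
Product: 12 2,4-dimethoxy-5-(pivaloyloxy)benzoic acid
Conditions: PivCl (1.2 equiv), NaOH (2.2 equiv), H2O/THF, 0 °C, N2; then 1 M HCl to pH 2
Reagents that add atoms: pivaloyl chloride (11), CC(C)(C)C(=O)Cl
Why: Schotten–Baumann O-acylation: in aqueous base the phenoxide is far more nucleophilic than the carboxylate, and any mixed anhydride is hydrolysed back, so only the aryl pivalate should persist.

**Step 6**
Reactants: 12 2,4-dimethoxy-5-(pivaloyloxy)benzoic acid
Product: 13 2,4-dimethoxy-5-(pivaloyloxy)benzoyl chloride
Conditions: (COCl)2 (1.3 equiv), DMF (cat.), CH2Cl2, 0 °C → rt; evaporate, use crude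
Reagents that add atoms: oxalyl chloride, O=C(Cl)C(=O)Cl
Why: Acid chloride formation through the Vilsmeier-type chloroiminium species is mild enough to leave the aryl pivalate and the methyl ethers intact.

**Step 7**
Reactants: 7 1-[3-(benzyloxy)-4-methoxyphenyl]-2-methoxyethan-1-one; 13 2,4-dimethoxy-5-(pivaloyloxy)benzoyl chloride
Product: 15 1-[3-(benzyloxy)-4-methoxyphenyl]-3-[2,4-dimethoxy-5-(pivaloyloxy)phenyl]-2-methoxypropane-1,3-dione (racemic at C2, enolisable), via lithium enolate 14 (not isolated)
Conditions: 7 (2.0 equiv), LiHMDS (2.0 equiv), THF, −78 °C; then 13 (1.0 equiv), −78 → 0 °C; aq. NH4Cl; surplus 7 recovered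
Reagents that add atoms: none
Why: Claisen-type C-acylation of a preformed lithium ketone enolate by an aroyl chloride should give the 1,3-diketone, the second enolate equivalent taking up the acidic C2–H of the product so that over-acylation is suppressed, while the hindered pivalate is not attacked at low temperature.

**Step 8**
Reactants: 15 (the benzyl-protected diketone)
Product: 16 1-(3-hydroxy-4-methoxyphenyl)-3-[2,4-dimethoxy-5-(pivaloyloxy)phenyl]-2-methoxypropane-1,3-dione (racemic at C2, enolisable)
Conditions: H2 (1 atm), 10% Pd/C, EtOAc, rt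
Reagents that add atoms: none
Why: Catalytic hydrogenolysis of a benzyl aryl ether is much faster than reduction of aryl ketones under 1 atm H2 in a neutral solvent, and the ester and methyl ethers are inert.

**Step 9**
Reactants: 16 (the phenolic diketone)
Product: 19 6-hydroxy-3,7-dimethoxy-2-[2,4-dimethoxy-5-(pivaloyloxy)phenyl]-4H-chromen-4-one, via phenoxonium cation 17 (not isolated), via 8aH-chromene-4,6-dione 18 (not isolated)
Conditions: graphite anode, Pt cathode, undivided cell, constant current (ca. 5 mA cm⁻², 2.0–2.1 F mol⁻¹), 2,6-lutidine (2 equiv), n-Bu4NPF6 (0.1 M), HFIP, rt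
Reagents that add atoms: none
Why: Proposed new method: at the carbon anode the only free phenol (O6–H of ring A) should lose two electrons and, to 2,6-lutidine, one proton to give phenoxonium ion 17, whose charge at the carbon para to oxygen (future C8a) is relayed onto the ortho methoxy group as a quinoid oxocarbenium; the oxygen of the ring-B carbonyl (keto or enol form) adds to that carbon to give dienone 18, which tautomerises to the 6-hydroxychromone. The closest known reactions are the oxidative para C–O couplings that turn 2,3'-dihydroxybenzophenones into 2-hydroxyxanthones and anodic dehydrogenative couplings of phenols with nucleophiles in HFIP. The pyranone closes in a six-membered mode, 6-exo-trig with respect to the C8=C8a bond of the quinoid cation (the C4a–C8a bond of the benzo ring ends up inside the new ring). No stereocentre survives, since C2 of 16 becomes sp2 and the C8a centre of 18 is lost on rearomatisation. The step needs oxidation of ring A only and attack para, not ortho, to the phenol oxygen: ring B has no free OH and its pivalate raises its potential, the para carbon leads to the more stable cross-conjugated dienone and is less crowded than the carbon between OH and the acyl group, and lutidine is too weak a base to form the diketone enolate that would otherwise be oxidised first. The charge is held near 2 F per mol and HFIP hydrogen bonding should shield product 19 from further oxidation.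

**Step 10**
Reactants: 19 (the 5'-pivalate of the flavone)
Product: 20 6,5'-dihydroxy-3,7,2',4'-tetramethoxyflavone
Conditions: K2CO3 (3 equiv), MeOH, rt, argon; then 1 M HCl to pH 4–5
Reagents that add atoms: none
Why: Carbonate-mediated methanolysis (transesterification) of the aryl pivalate expels a good phenoxide leaving group, while the methyl ethers and the 3-methoxyflavone core should be stable to K2CO3/MeOH at room temperature.

**Compound list**
1 | 5-bromo-2-methoxyphenol | COc1ccc(Br)cc1O | starting material
2 | benzyl bromide | BrCc1ccccc1 | starting material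
3 | 2-(benzyloxy)-4-bromo-1-methoxybenzene | COc1ccc(Br)cc1OCc1ccccc1 | intermediate
4 | N,2-dimethoxy-N-methylacetamide | COCC(=O)N(C)OC | starting material
5 | [3-(benzyloxy)-4-methoxyphenyl]lithium (formed in the flask, not isolated) | [Li]c1ccc(OC)c(OCc2ccccc2)c1 | intermediate
6 | lithium 1-[3-(benzyloxy)-4-methoxyphenyl]-2-methoxy-1-[methoxy(methyl)amino]ethan-1-olate, racemic (formed in the flask, not isolated) | [Li]OC(COC)(N(C)OC)c1ccc(OC)c(OCc2ccccc2)c1 | intermediate
7 | 1-[3-(benzyloxy)-4-methoxyphenyl]-2-methoxyethan-1-one | COCC(=O)c1ccc(OC)c(OCc2ccccc2)c1 | intermediate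
8 | 2,4-dimethoxybenzoic acid | COc1ccc(C(=O)O)c(OC)c1 | starting material
9 | 5-bromo-2,4-dimethoxybenzoic acid | COc1cc(OC)c(C(=O)O)cc1Br | intermediate
10 | 5-hydroxy-2,4-dimethoxybenzoic acid | COc1cc(OC)c(C(=O)O)cc1O | intermediate
11 | pivaloyl chloride | CC(C)(C)C(=O)Cl | starting material
12 | 2,4-dimethoxy-5-(pivaloyloxy)benzoic acid | COc1cc(OC)c(C(=O)O)cc1OC(=O)C(C)(C)C | intermediate
13 | 2,4-dimethoxy-5-(pivaloyloxy)benzoyl chloride | COc1cc(OC)c(C(Cl)=O)cc1OC(=O)C(C)(C)C | intermediate
14 | lithium enolate of 7, drawn as the chelated Z isomer, geometry of no consequence (formed in the flask, not isolated) | [Li]O/C(=C\OC)c1ccc(OC)c(OCc2ccccc2)c1 | intermediate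
15 | 1-[3-(benzyloxy)-4-methoxyphenyl]-3-[2,4-dimethoxy-5-(pivaloyloxy)phenyl]-2-methoxypropane-1,3-dione, racemic at C2 | COc1ccc(C(=O)C(OC)C(=O)c2cc(OC(=O)C(C)(C)C)c(OC)cc2OC)cc1OCc1ccccc1 | intermediate
16 | 1-(3-hydroxy-4-methoxyphenyl)-3-[2,4-dimethoxy-5-(pivaloyloxy)phenyl]-2-methoxypropane-1,3-dione, racemic at C2 | COc1ccc(C(=O)C(OC)C(=O)c2cc(OC(=O)C(C)(C)C)c(OC)cc2OC)cc1O | intermediate
17 | phenoxonium cation of 16, drawn with the charge at the carbon para to oxygen (formed at the anode, not isolated) | O=C1C=C(C(=O)C(OC)C(=O)c2cc(OC(=O)C(C)(C)C)c(OC)cc2OC)[CH+]C=C1OC | intermediate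
18 | 3,7-dimethoxy-2-[2,4-dimethoxy-5-(pivaloyloxy)phenyl]-8aH-chromene-4,6-dione, racemic at C8a (formed in the cell, not isolated) | COC1=CC2OC(c3cc(OC(=O)C(C)(C)C)c(OC)cc3OC)=C(OC)C(=O)C2=CC1=O | intermediate
19 | 6-hydroxy-3,7-dimethoxy-2-[2,4-dimethoxy-5-(pivaloyloxy)phenyl]-4H-chromen-4-one | CC(C)(C)C(=O)Oc1cc(-c2oc3cc(OC)c(O)cc3c(=O)c2OC)c(OC)cc1OC | intermediate
20 | 6,5'-dihydroxy-3,7,2',4'-tetramethoxyflavone | COc1cc(OC)c(-c2oc3cc(OC)c(O)cc3c(=O)c2OC)cc1O | target

**Step count**
Total: 10 steps. Longest linear sequence: 8 steps (steps 3, 4, 5, 6, 7, 8, 9, 10, from 8 to 20). The A-ring branch (steps 1 and 2) joins at step 7.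

**Steps most likely to fail**

Step 9 (proposed new method). The anode may oxidise the diketone enol in place of the phenol, the closure may take place ortho to the phenol oxygen (between OH and the acyl group), or the product phenol, which now carries a para oxygen, may be oxidised further. The fallback uses a copper-catalysed intramolecular O-arylation. It sets out from 7 and returns at 19. Ring iodination of 7 with I2/CF3CO2Ag in CH2Cl2, para to the benzyloxy group, should give 1-[5-(benzyloxy)-2-iodo-4-methoxyphenyl]-2-methoxyethan-1-one F1. Deprotonation with LiHMDS in THF at −78 °C gives its lithium enolate F2, which is acylated with 13 to 1-[5-(benzyloxy)-2-iodo-4-methoxyphenyl]-3-[2,4-dimethoxy-5-(pivaloyloxy)phenyl]-2-methoxypropane-1,3-dione F3. Ullmann-type O-arylation of the enol (CuI, 1,10-phenanthroline, Cs2CO3, DMF, 80 °C), a standard way from 1-(2-haloaryl)-1,3-diketones to flavones, should close the pyranone to 6-(benzyloxy)-3,7-dimethoxy-2-[2,4-dimethoxy-5-(pivaloyloxy)phenyl]-4H-chromen-4-one F4. Hydrogenolysis (H2, Pd/C, EtOAc) then gives 19.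

Step 7. The enolate may be acylated on oxygen to give an enol ester, the product enolate may be acylated a second time, or the amide base may consume the acid chloride. The fallback is an aldol addition followed by oxidation. It sets out from 13 and returns at 15. Reduction of 13 with LiAlH(Ot-Bu)3 in THF at −78 °C should give 5-formyl-2,4-dimethoxyphenyl pivalate F5. Addition of enolate 14 to F5 at −78 °C gives 1-[3-(benzyloxy)-4-methoxyphenyl]-3-[2,4-dimethoxy-5-(pivaloyloxy)phenyl]-3-hydroxy-2-methoxypropan-1-one F6 as a diastereomer mixture, which converges on oxidation. Dess–Martin periodinane (NaHCO3, CH2Cl2) then gives 15.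

Step 4. Protodebromination, inhibition of the catalyst by the carboxylate, or air oxidation of the electron-rich phenolate at 100 °C may erode the hydroxylation. The fallback is borylation followed by oxidation on the ester. It sets out from 9 and returns at 10. Fischer esterification (MeOH, H2SO4, reflux) gives methyl 5-bromo-2,4-dimethoxybenzoate F7. Miyaura borylation (B2pin2, Pd(dppf)Cl2, KOAc, dioxane, 90 °C) gives methyl 2,4-dimethoxy-5-(4,4,5,5-tetramethyl-1,3,2-dioxaborolan-2-yl)benzoate F8. Oxidation with H2O2/NaOH in THF/H2O at 0 °C gives methyl 5-hydroxy-2,4-dimethoxybenzoate F9. Saponification (LiOH, THF/H2O, then HCl) gives 10.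

**Further compounds**
F1 | step 9 | 1-[5-(benzyloxy)-2-iodo-4-methoxyphenyl]-2-methoxyethan-1-one | COCC(=O)c1cc(OCc2ccccc2)c(OC)cc1I
F2 | step 9 | lithium enolate of F1 (chelated Z isomer drawn, not isolated) | [Li]O/C(=C\OC)c1cc(OCc2ccccc2)c(OC)cc1I
F3 | step 9 | 1-[5-(benzyloxy)-2-iodo-4-methoxyphenyl]-3-[2,4-dimethoxy-5-(pivaloyloxy)phenyl]-2-methoxypropane-1,3-dione, racemic at C2 | COc1cc(I)c(C(=O)C(OC)C(=O)c2cc(OC(=O)C(C)(C)C)c(OC)cc2OC)cc1OCc1ccccc1
F4 | step 9 | 6-(benzyloxy)-3,7-dimethoxy-2-[2,4-dimethoxy-5-(pivaloyloxy)phenyl]-4H-chromen-4-one | CC(C)(C)C(=O)Oc1cc(-c2oc3cc(OC)c(OCc4ccccc4)cc3c(=O)c2OC)c(OC)cc1OC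
F5 | step 7 | 5-formyl-2,4-dimethoxyphenyl pivalate | CC(C)(C)C(=O)Oc1cc(C=O)c(OC)cc1OC
F6 | step 7 | 1-[3-(benzyloxy)-4-methoxyphenyl]-3-[2,4-dimethoxy-5-(pivaloyloxy)phenyl]-3-hydroxy-2-methoxypropan-1-one, mixture of racemic diastereomers | COc1ccc(C(=O)C(OC)C(O)c2cc(OC(=O)C(C)(C)C)c(OC)cc2OC)cc1OCc1ccccc1
F7 | step 4 | methyl 5-bromo-2,4-dimethoxybenzoate | COC(=O)c1cc(Br)c(OC)cc1OC
F8 | step 4 | methyl 2,4-dimethoxy-5-(4,4,5,5-tetramethyl-1,3,2-dioxaborolan-2-yl)benzoate | COC(=O)c1cc(B2OC(C)(C)C(C)(C)O2)c(OC)cc1OC
F9 | step 4 | methyl 5-hydroxy-2,4-dimethoxybenzoate | COC(=O)c1cc(O)c(OC)cc1OC
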